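48% of left-handed product against 12% of right-handed product: that is where the blue run stood after 10.0 min, and I built my reckoning on such ratios.

in all of them: left-handed substrate 0.10 M; right-handed substrate 0.10 M

| charge | coupling partner | racemization catalyst | remark | time |
|---|---|---|---|---|
| grey | 0.40 M | 10 mM | the very flask that is asked about, followed so far |  |
| blue | 0.40 M | 6.7 mM | run made earlier |  |
| flask | 0.400 M | 10 mM |  | 15 min |

| run | time / min | left-handed product / % | right-handed product / % |
|---|---|---|---|
| grey | 0.417 | 22 | 5 |
| grey | 1.00 | 30 | 10 |
| grey | 2.00 | 35 | 11 |
| grey | 3.00 | 40 | 10 |
| blue | 0.833 | 31 | 9 |
| blue | 2.00 | 39 | 11 |
| blue | 5.00 | 46 | 11 |
| blue | 10.0 | 48 | 12 |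

(readings scatter by 1.5 percentage points)

* left-handed product and right-handed product together, in percent of the left-handed substrate and right-handed substrate charged together, at 15 min
* excess of left-handed product over right-handed product in the product at 15 min
* whether the exchange between left-handed substrate and right-handed substrate keeps pace with the reaction: how far the product's excess at 15 min gets from its value without exchange to its value with instant exchange (above 80% keeps pace, below 20% hardly takes part, else lags behind)

- coupling partner is single-handed; left-handed substrate and right-handed substrate are mirror images of each other, charged as a racemate, each of them at the stated concentration
- reactions considered so far: 2 coupling partner -> homo dimer; coupling partner -> decomposition product; coupling partner + right-handed substrate -> right-handed product; racemization catalyst -> spent catalyst; left-handed substrate + racemization catalyst <-> right-handed substrate + racemization catalyst; coupling partner + left-handed substrate -> left-handed product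
- an excess is the difference of the two amounts in percent of their sum
- an excess is below zero if the other one leads
- the handed part of coupling partner does not stay in what it makes, so the products of the two hands are mirror images too

I read the run in slow motion. In the first instants of the grey run, by 0.417 min, the two products already made 27.0% of the charge. In the middle, at 2.00 min, the grey run read 46.0% and the blue run 50.0%, so at that time these readings showed no extra conversion for grey's larger catalyst charge. Towards the end, blue gained 3 percentage points between 5.00 min and 10.0 min with 40.0% of the substrate unreacted. My suspect was therefore the coupling partner, which the dimer path also consumes, and I expected a total a little above blue's.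

For the excess I followed one molecule of coupling partner to its fork. While exchange holds the substrates racemic, it takes left-handed over right-handed substrate at a fixed ratio, the selectivity factor, which I pooled from all the readings as left-handed over right-handed product: 3.68. That reading gives an excess of 57.3%. Without exchange, blue's 48% of left-handed product would have come with about 29.2% of right-handed product. Blue read 12%, so I judged that exchange kept pace.

The forecast gave a total of 61% (56% to 67%) and an excess of 61% (54% to 67%), above my figure, and on pace said keeps pace: “Exchange therefore keeps up even with less catalyst”.

The flask gave a total of 64.5% at an excess of 54.1%; on pace, keeps pace, 94% of the way.

    2 coupling partner → homo dimer (k = 0.0490 L mol⁻¹ s⁻¹)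
    coupling partner → decomposition product (k = 1.70 × 10⁻⁵ s⁻¹)
    coupling partner + right-handed substrate → right-handed product (k = 0.0210 L mol⁻¹ s⁻¹)
    racemization catalyst → spent catalyst (k = 0.0130 s⁻¹)
    left-handed substrate + racemization catalyst ⇌ right-handed substrate + racemization catalyst, rate k5*[racemization catalyst]*[left-handed substrate] forward; the back reaction follows from the equilibrium constant (k = 23.0 L mol⁻¹ s⁻¹)
    coupling partner + left-handed substrate → left-handed product (k = 0.0730 L mol⁻¹ s⁻¹)

In the flask at 0.250 min, coupling used left-handed substrate at 0.088 of the rate of the forward exchange step, while the racemization catalyst decayed with a half-life of 0.89 min by its own path. At 1.50 min, the flask held 31.0% of its catalyst charge beside 15.6% of its partner charge. At 15.0 min, what was left of the two substrates in the flask showed an excess of 7.85% of right-handed substrate, and the product's excess stood 3.2 points under my figure and 6.9 points under the forecast. For the neighbour with 0.10 M of coupling partner, a quarter of this charge, 3.68 again gives 57.3%; the computed flask gave 54.9% at a total of 32.8%.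

All runs were computed for substances that don't exist, noise included.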